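**Retrosynthetic overview**

Neolignan numbering is used: C7 is the benzylic carbinol on the guaiacyl ring (ring A), C8 carries the ether oxygen to the 2,6-dimethoxyphenyl ring (ring B), and C9 is the hydroxymethyl carbon.
The strategy rests on reading the erythro (7R,8S) pair C7(OH)–C8(O-ring B), with its C9 hydroxymethyl, as an anti β-aryloxy homoallylic alcohol whose vinyl CH becomes C9.
Disconnections, backwards: four silyl ethers (fluoride); the ring B–C(=O) bond (aryllithium from an aryl bromide plus an O-silyl glycolic Weinreb amide); C9 from the vinyl group (oxidative cleavage, reduction); C7–C8 by a chiral-phosphoric-acid-catalysed anti allylboration of O-silyl vanillin with an (E)-γ-aryloxyallyl boronate that already carries the ring B oxygen; that boronate from 4-bromo-2,6-dimethoxyphenol by O-allylation and an iridium-catalysed double-bond shift.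
No ring is formed; rings A and B are bought, and bonds are made in the order ring B O–CH2 (C3 unit), C7–C8, ring B–acyl.

Key step: step 4

Remark on the chemistry: the sense of induction is assigned by analogy. The R acid is taken to favour Re-face attack on aryl aldehydes, so the S acid should give Si-face attack and 7R. If the first run shows the opposite sense, the enantiomeric acid is used with no other change.

**Route**

Step 1
Reactants: 1 4-bromo-2,6-dimethoxyphenol; 2 (E)-2-(3-chloroprop-1-en-1-yl)-4,4,5,5-tetramethyl-1,3,2-dioxaborolane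
Product: 3 (E)-2-[3-(4-bromo-2,6-dimethoxyphenoxy)prop-1-en-1-yl]-4,4,5,5-tetramethyl-1,3,2-dioxaborolane
Conditions: K2CO3 (1.5 equiv), DMF, 40 °C
Reagents that add atoms: none
Why: Williamson ether synthesis, in which the phenoxide displaces the primary allylic chloride by SN2; the alkenyl pinacol boronate tolerates carbonate base and the E double bond is not touched.

Step 2
Reactants: 3 (E)-2-[3-(4-bromo-2,6-dimethoxyphenoxy)prop-1-en-1-yl]-4,4,5,5-tetramethyl-1,3,2-dioxaborolane
Product: 4 (E)-2-[3-(4-bromo-2,6-dimethoxyphenoxy)prop-2-en-1-yl]-4,4,5,5-tetramethyl-1,3,2-dioxaborolane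
Conditions: [Ir(cod)(PPh2Me)2]PF6 (3 mol%, activated with H2, then degassed), THF, rt
Reagents that add atoms: none
Why: Metal-hydride olefin isomerisation (hydrometalation, then β-hydride elimination from the O-CH2 carbon) moves the double bond from boron into conjugation with oxygen, and the cationic iridium hydride is known to give the E enol ether from γ-oxygenated alkenyl boronates and allyl aryl ethers; 4 is kept cold and free of acid and used promptly.

Step 3
Reactants: 5 vanillin (4-hydroxy-3-methoxybenzaldehyde)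
Product: 6 4-(tert-butyldimethylsilyloxy)-3-methoxybenzaldehyde
Conditions: TBSCl, imidazole, DMF, rt
Reagents that add atoms: tert-butyldimethylsilyl chloride, CC(C)(C)[Si](C)(C)Cl
Why: Standard imidazole-mediated silylation of the phenol, which removes the acidic proton that would quench the acid catalyst and the boronate in the next step.

Step 4
Reactants: 4 (E)-2-[3-(4-bromo-2,6-dimethoxyphenoxy)prop-2-en-1-yl]-4,4,5,5-tetramethyl-1,3,2-dioxaborolane; 6 4-(tert-butyldimethylsilyloxy)-3-methoxybenzaldehyde
Product: 8 (1R,2S)-2-(4-bromo-2,6-dimethoxyphenoxy)-1-[4-(tert-butyldimethylsilyloxy)-3-methoxyphenyl]but-3-en-1-ol, via pinacol borate ester 7 (not isolated)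
Conditions: (S)-3,3'-bis(2,4,6-triisopropylphenyl)-1,1'-binaphthyl-2,2'-diyl hydrogen phosphate (10 mol%), 4 Å molecular sieves, toluene, −30 to 0 °C; aq NaHCO3 work-up
Reagents that add atoms: none
Why: The phosphoric acid hydrogen-bonds to a pinacol oxygen of 4 while its phosphoryl oxygen contacts the formyl hydrogen of 6, and the aldehyde carbon (C7) then bonds to the γ-carbon of 4 (C8) with allylic transposition through a closed six-membered chair (Zimmerman–Traxler) transition state; the closest known reaction type is the BINOL-phosphoric-acid-catalysed allylboration of aryl aldehydes with γ-substituted and γ-alkoxy allyl pinacolboronates, here applied to a γ-aryloxy reagent. No ring is closed in the product: only the transition state is cyclic, and it collapses to borate 7, which is hydrolysed on work-up. The anti (erythro) relationship is fixed by the E geometry of 4, which places the aryloxy group equatorial beside the equatorial aryl group of the aldehyde. The absolute configuration is fixed by the catalyst, whose 3,3'-aryl groups should leave only the Si face of the aldehyde open, giving 7R and therefore 8S. The step needs enantiofacial selectivity (from the catalyst) and anti diastereoselectivity (from the geometric purity of 4); a non-enolisable aryl aldehyde is the substrate class this catalysis handles best, although the donor substituents of 6 will slow the addition.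

Step 5
Reactants: 8 (1R,2S)-2-(4-bromo-2,6-dimethoxyphenoxy)-1-[4-(tert-butyldimethylsilyloxy)-3-methoxyphenyl]but-3-en-1-ol
Product: 9 (1R,2S)-2-(4-bromo-2,6-dimethoxyphenoxy)-1-(tert-butyldimethylsilyloxy)-1-[4-(tert-butyldimethylsilyloxy)-3-methoxyphenyl]but-3-ene (C7 O-TBS ether of 8)
Conditions: TBSOTf, 2,6-lutidine, CH2Cl2, −78 to 0 °C
Reagents that add atoms: tert-butyldimethylsilyl triflate, CC(C)(C)[Si](C)(C)OS(=O)(=O)C(F)(F)F
Why: Silyl triflate with a hindered base silylates the crowded secondary benzylic hydroxyl without ionising it, and capping C7–OH prevents retro-aldol cleavage once C9 becomes an aldehyde.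

Step 6
Reactants: 9 C7 O-TBS ether of 8
Product: 11 (2R,3R)-2-(4-bromo-2,6-dimethoxyphenoxy)-3-(tert-butyldimethylsilyloxy)-3-[4-(tert-butyldimethylsilyloxy)-3-methoxyphenyl]propanal, via vicinal diol 10 (not isolated)
Conditions: OsO4 (2 mol%), NaIO4 (4 equiv), 2,6-lutidine (2 equiv), 1,4-dioxane/H2O 3:1, rt
Reagents that add atoms: osmium tetroxide, O=[Os](=O)(=O)=O (delivers the aldehyde oxygen); sodium periodate, [Na+].[O-]I(=O)(=O)=O (re-oxidises osmium and cleaves the diol)
Why: Lemieux–Johnson oxidation dihydroxylates the only C=C to diol 10, which periodate cleaves with loss of the terminal carbon; ozone is avoided because of the electron-rich arenes, the lutidine buffer limits epimerisation at C8, and no stereocentre is changed (the R descriptor at C8 reflects only the new CIP priority of CHO).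

Step 7
Reactants: 11 (2R,3R)-2-(4-bromo-2,6-dimethoxyphenoxy)-3-(tert-butyldimethylsilyloxy)-3-[4-(tert-butyldimethylsilyloxy)-3-methoxyphenyl]propanal
Product: 12 (2S,3R)-2-(4-bromo-2,6-dimethoxyphenoxy)-3-(tert-butyldimethylsilyloxy)-3-[4-(tert-butyldimethylsilyloxy)-3-methoxyphenyl]propan-1-ol
Conditions: NaBH4, THF/MeOH, −20 to 0 °C (crude 11 used at once)
Reagents that add atoms: none
Why: Borohydride reduction of the aldehyde at low temperature should outrun enolisation and β-elimination of the silyloxy group, so the configurationally labile α-aryloxy aldehyde is converted into the stable C9 alcohol with C7 and C8 unchanged.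

Step 8
Reactants: 12 (2S,3R)-2-(4-bromo-2,6-dimethoxyphenoxy)-3-(tert-butyldimethylsilyloxy)-3-[4-(tert-butyldimethylsilyloxy)-3-methoxyphenyl]propan-1-ol
Product: 13 (1R,2S)-2-(4-bromo-2,6-dimethoxyphenoxy)-1,3-bis(tert-butyldimethylsilyloxy)-1-[4-(tert-butyldimethylsilyloxy)-3-methoxyphenyl]propane
Conditions: TBSCl, imidazole, DMF, rt
Reagents that add atoms: tert-butyldimethylsilyl chloride, CC(C)(C)[Si](C)(C)Cl
Why: Routine silylation of the primary hydroxyl removes the last acidic proton before the organolithium step, and would also restore the aryl silyl ether should any have been lost during the reduction.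

Step 9
Reactants: 14 methyl glycolate
Product: 15 methyl 2-(tert-butyldimethylsilyloxy)acetate
Conditions: TBSCl, imidazole, CH2Cl2, 0 °C to rt
Reagents that add atoms: tert-butyldimethylsilyl chloride, CC(C)(C)[Si](C)(C)Cl
Why: Standard silylation of a primary alcohol; the methyl ester is untouched.

Step 10
Reactants: 15 methyl 2-(tert-butyldimethylsilyloxy)acetate
Product: 16 2-(tert-butyldimethylsilyloxy)-N-methoxy-N-methylacetamide
Conditions: MeNH(OMe)·HCl (1.5 equiv), i-PrMgCl (3 equiv), THF, −20 to 0 °C
Reagents that add atoms: N,O-dimethylhydroxylamine hydrochloride, CNOC.Cl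
Why: Direct ester aminolysis by the chloromagnesium amide formed in situ from the hydroxylamine salt and the Grignard reagent, a standard way to make Weinreb amides from methyl esters.

Step 11
Reactants: 13 (1R,2S)-2-(4-bromo-2,6-dimethoxyphenoxy)-1,3-bis(tert-butyldimethylsilyloxy)-1-[4-(tert-butyldimethylsilyloxy)-3-methoxyphenyl]propane; 16 2-(tert-butyldimethylsilyloxy)-N-methoxy-N-methylacetamide
Product: 19 2-(tert-butyldimethylsilyloxy)-1-{4-[(1R,2S)-1,3-bis(tert-butyldimethylsilyloxy)-1-(4-(tert-butyldimethylsilyloxy)-3-methoxyphenyl)propan-2-yl]oxy-3,5-dimethoxyphenyl}ethan-1-one, via aryllithium 17 (not isolated), via tetrahedral lithium adduct 18 (not isolated)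
Conditions: t-BuLi (2.1 equiv), THF, −78 °C; then 16, −78 to −40 °C; aq NH4Cl
Reagents that add atoms: none
Why: Bromine–lithium exchange followed by Weinreb ketone synthesis, in which the chelated tetrahedral adduct 18 survives until work-up so that only the mono-acylated ketone forms; at −78 °C the silyl ethers and both stereocentres are not affected.

Step 12
Reactants: 19 tetrakis-TBS ether of the target
Product: 20 2-hydroxy-1-{4-[(1R,2S)-1,3-dihydroxy-1-(4-hydroxy-3-methoxyphenyl)propan-2-yl]oxy-3,5-dimethoxyphenyl}ethan-1-one (CNP0282675.1, 7R,8S)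
Conditions: Bu4NF/AcOH (1:1, 6 equiv), THF, 0 °C to rt
Reagents that add atoms: none
Why: Fluoride-driven cleavage of all four silyl ethers (Si–F bond formation); the acetic acid buffer keeps the medium near neutral, so the α-hydroxy ketone is not exposed to strong base and the p-hydroxybenzylic C7 is not ionised or epimerised.

**Compound list**

1 | 4-bromo-2,6-dimethoxyphenol | COc1cc(Br)cc(OC)c1O | starting material
2 | (E)-2-(3-chloroprop-1-en-1-yl)-4,4,5,5-tetramethyl-1,3,2-dioxaborolane | ClC/C=C/B1OC(C)(C)C(C)(C)O1 | starting material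
3 | (E)-2-[3-(4-bromo-2,6-dimethoxyphenoxy)prop-1-en-1-yl]-4,4,5,5-tetramethyl-1,3,2-dioxaborolane | COc1cc(Br)cc(OC)c1OC/C=C/B1OC(C)(C)C(C)(C)O1 | intermediate
4 | (E)-2-[3-(4-bromo-2,6-dimethoxyphenoxy)prop-2-en-1-yl]-4,4,5,5-tetramethyl-1,3,2-dioxaborolane | COc1cc(Br)cc(OC)c1O/C=C/CB1OC(C)(C)C(C)(C)O1 | intermediate
5 | vanillin (4-hydroxy-3-methoxybenzaldehyde) | COc1cc(C=O)ccc1O | starting material
6 | 4-(tert-butyldimethylsilyloxy)-3-methoxybenzaldehyde | COc1cc(C=O)ccc1O[Si](C)(C)C(C)(C)C | intermediate
7 | pinacol borate ester of alcohol 8 (O–B bond at C7, 1R,2S) | COc1cc([C@@H](OB3OC(C)(C)C(C)(C)O3)[C@H](C=C)Oc2c(OC)cc(Br)cc2OC)ccc1O[Si](C)(C)C(C)(C)C | intermediate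
8 | (1R,2S)-2-(4-bromo-2,6-dimethoxyphenoxy)-1-[4-(tert-butyldimethylsilyloxy)-3-methoxyphenyl]but-3-en-1-ol | COc1cc([C@@H](O)[C@H](C=C)Oc2c(OC)cc(Br)cc2OC)ccc1O[Si](C)(C)C(C)(C)C | intermediate
9 | (1R,2S)-2-(4-bromo-2,6-dimethoxyphenoxy)-1-(tert-butyldimethylsilyloxy)-1-[4-(tert-butyldimethylsilyloxy)-3-methoxyphenyl]but-3-ene | COc1cc([C@@H](O[Si](C)(C)C(C)(C)C)[C@H](C=C)Oc2c(OC)cc(Br)cc2OC)ccc1O[Si](C)(C)C(C)(C)C | intermediate
10 | (2RS,3S,4R)-3-(4-bromo-2,6-dimethoxyphenoxy)-4-(tert-butyldimethylsilyloxy)-4-[4-(tert-butyldimethylsilyloxy)-3-methoxyphenyl]butane-1,2-diol (both epimers at C2) | COc1cc([C@@H](O[Si](C)(C)C(C)(C)C)[C@H](C(O)CO)Oc2c(OC)cc(Br)cc2OC)ccc1O[Si](C)(C)C(C)(C)C | intermediate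
11 | (2R,3R)-2-(4-bromo-2,6-dimethoxyphenoxy)-3-(tert-butyldimethylsilyloxy)-3-[4-(tert-butyldimethylsilyloxy)-3-methoxyphenyl]propanal | COc1cc([C@@H](O[Si](C)(C)C(C)(C)C)[C@H](C=O)Oc2c(OC)cc(Br)cc2OC)ccc1O[Si](C)(C)C(C)(C)C | intermediate
12 | (2S,3R)-2-(4-bromo-2,6-dimethoxyphenoxy)-3-(tert-butyldimethylsilyloxy)-3-[4-(tert-butyldimethylsilyloxy)-3-methoxyphenyl]propan-1-ol | COc1cc([C@@H](O[Si](C)(C)C(C)(C)C)[C@H](CO)Oc2c(OC)cc(Br)cc2OC)ccc1O[Si](C)(C)C(C)(C)C | intermediate
13 | (1R,2S)-2-(4-bromo-2,6-dimethoxyphenoxy)-1,3-bis(tert-butyldimethylsilyloxy)-1-[4-(tert-butyldimethylsilyloxy)-3-methoxyphenyl]propane | COc1cc([C@@H](O[Si](C)(C)C(C)(C)C)[C@H](CO[Si](C)(C)C(C)(C)C)Oc2c(OC)cc(Br)cc2OC)ccc1O[Si](C)(C)C(C)(C)C | intermediate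
14 | methyl glycolate | COC(=O)CO | starting material
15 | methyl 2-(tert-butyldimethylsilyloxy)acetate | COC(=O)CO[Si](C)(C)C(C)(C)C | intermediate
16 | 2-(tert-butyldimethylsilyloxy)-N-methoxy-N-methylacetamide | CON(C)C(=O)CO[Si](C)(C)C(C)(C)C | intermediate
17 | aryllithium derived from 13 (lithium in place of bromine on ring B) | COc1cc([C@@H](O[Si](C)(C)C(C)(C)C)[C@H](CO[Si](C)(C)C(C)(C)C)Oc2c(OC)cc([Li])cc2OC)ccc1O[Si](C)(C)C(C)(C)C | intermediate
18 | lithium alkoxide of the N-methoxy-N-methyl hemiaminal formed from 17 and 16 (tetrahedral adduct) | COc1cc([C@@H](O[Si](C)(C)C(C)(C)C)[C@H](CO[Si](C)(C)C(C)(C)C)Oc2c(OC)cc(C(O[Li])(N(C)OC)CO[Si](C)(C)C(C)(C)C)cc2OC)ccc1O[Si](C)(C)C(C)(C)C | intermediate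
19 | 2-(tert-butyldimethylsilyloxy)-1-{4-[(1R,2S)-1,3-bis(tert-butyldimethylsilyloxy)-1-(4-(tert-butyldimethylsilyloxy)-3-methoxyphenyl)propan-2-yl]oxy-3,5-dimethoxyphenyl}ethan-1-one | COc1cc([C@@H](O[Si](C)(C)C(C)(C)C)[C@H](CO[Si](C)(C)C(C)(C)C)Oc2c(OC)cc(C(=O)CO[Si](C)(C)C(C)(C)C)cc2OC)ccc1O[Si](C)(C)C(C)(C)C | intermediate
20 | 2-hydroxy-1-{4-[(1R,2S)-1,3-dihydroxy-1-(4-hydroxy-3-methoxyphenyl)propan-2-yl]oxy-3,5-dimethoxyphenyl}ethan-1-one (CNP0282675.1) | COc1cc([C@@H](O)[C@H](CO)Oc2c(OC)cc(C(=O)CO)cc2OC)ccc1O | target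

**Step count and risks**

Total step count: 12. Longest linear sequence: 9 steps (steps 1, 2, 4, 5, 6, 7, 8, 11, 12).

Steps most likely to fail:

1. Step 4. The addition to the donor-substituted aldehyde may be slow enough for the uncatalysed background reaction to compete. The bulky 2,6-dimethoxyaryloxy group may also disturb the catalyst pocket and weaken discrimination between the aldehyde faces. The anti relationship should survive either way, because it comes from the closed transition state. The fallback replaces catalysis by resolution; it sets out from 4 and 6 and comes back at 8. Compounds 4 and 6 are heated without catalyst in toluene at 60 °C, which should give the anti product as a racemate: borate 7 together with the mirror-image borate F1, hydrolysed on work-up to 8 together with the enantiomeric (1S,2R) alcohol F2. The mixture is esterified with (S)-O-methylmandelic acid (N,N'-dicyclohexylcarbodiimide, catalytic 4-(dimethylamino)pyridine, CH2Cl2, 0 °C). This gives the (S)-O-methylmandelate ester of 8 F3 and the (S)-O-methylmandelate ester of the enantiomer F4, which are diastereomers and are separated by chromatography. Ester F3 is cleaved with i-Bu2AlH (CH2Cl2, −78 °C) to return 8.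

2. Step 2. The isomerisation may stall through catalyst deactivation, the E geometry may erode through over-equilibration, or the acid- and moisture-sensitive enol ether allylboronate may decompose on isolation. The fallback builds the E enol ether first and installs boron last; it sets out from 1 and comes back at 4. Phenol 1 is added to ethyl propiolate (catalytic 1,4-diazabicyclo[2.2.2]octane, CH2Cl2, rt) to give ethyl (E)-3-(4-bromo-2,6-dimethoxyphenoxy)acrylate F5. Reduction with i-Bu2AlH (CH2Cl2, −78 °C) gives (E)-3-(4-bromo-2,6-dimethoxyphenoxy)prop-2-en-1-ol F6, and acetylation (Ac2O, pyridine, 0 °C) gives (E)-3-(4-bromo-2,6-dimethoxyphenoxy)allyl acetate F7. Allylic borylation with B2pin2 and Pd2(dba)3 (catalytic, phosphine-free) in DMSO at 50 °C should place boron at the unsubstituted allyl terminus with E geometry and give 4. Phosphine-free zerovalent palladium is expected to ionise the allylic acetate much faster than it inserts into the electron-rich aryl bromide.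

3. Step 11. The exchange may be incomplete, the aryllithium may be quenched by proton transfer from the α-CH2 of the amide, or the alkyllithium may attack the aryl silyl ether. The fallback attaches the two-carbon unit by cross-coupling without any organolithium; it sets out from 13 and comes back at 20. Stille coupling of 13 with tributyl(1-ethoxyvinyl)stannane (Pd(PPh3)4, toluene, 100 °C) gives the 1-ethoxyvinyl arene F8. Dihydroxylation of this enol ether (catalytic OsO4, N-methylmorpholine N-oxide, acetone/H2O, rt) gives the hemiketal diol F9, which loses ethanol in the flask to give the tris-silylated hydroxyacetyl ketone F10. Ketone F10 is desilylated under the buffered fluoride conditions of step 12 to give 20.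

**Further compounds**

F1 | step 4 | pinacol borate ester of the (1S,2R) alcohol (mirror image of 7) | COc1cc([C@H](OB3OC(C)(C)C(C)(C)O3)[C@@H](C=C)Oc2c(OC)cc(Br)cc2OC)ccc1O[Si](C)(C)C(C)(C)C
F2 | step 4 | (1S,2R)-2-(4-bromo-2,6-dimethoxyphenoxy)-1-[4-(tert-butyldimethylsilyloxy)-3-methoxyphenyl]but-3-en-1-ol (enantiomer of 8) | COc1cc([C@H](O)[C@@H](C=C)Oc2c(OC)cc(Br)cc2OC)ccc1O[Si](C)(C)C(C)(C)C
F3 | step 4 | (S)-O-methylmandelate ester of 8 | COc1cc([C@@H](OC(=O)[C@@H](OC)c3ccccc3)[C@H](C=C)Oc2c(OC)cc(Br)cc2OC)ccc1O[Si](C)(C)C(C)(C)C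
F4 | step 4 | (S)-O-methylmandelate ester of the enantiomer F2 | COc1cc([C@H](OC(=O)[C@@H](OC)c3ccccc3)[C@@H](C=C)Oc2c(OC)cc(Br)cc2OC)ccc1O[Si](C)(C)C(C)(C)C
F5 | step 2 | ethyl (E)-3-(4-bromo-2,6-dimethoxyphenoxy)acrylate | CCOC(=O)/C=C/Oc1c(OC)cc(Br)cc1OC
F6 | step 2 | (E)-3-(4-bromo-2,6-dimethoxyphenoxy)prop-2-en-1-ol | OC/C=C/Oc1c(OC)cc(Br)cc1OC
F7 | step 2 | (E)-3-(4-bromo-2,6-dimethoxyphenoxy)allyl acetate | CC(=O)OC/C=C/Oc1c(OC)cc(Br)cc1OC
F8 | step 11 | 1-ethoxyvinyl arene (1-ethoxyvinyl in place of bromine in 13) | COc1cc([C@@H](O[Si](C)(C)C(C)(C)C)[C@H](CO[Si](C)(C)C(C)(C)C)Oc2c(OC)cc(C(=C)OCC)cc2OC)ccc1O[Si](C)(C)C(C)(C)C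
F9 | step 11 | hemiketal diol from dihydroxylation of F8 (not isolated) | COc1cc([C@@H](O[Si](C)(C)C(C)(C)C)[C@H](CO[Si](C)(C)C(C)(C)C)Oc2c(OC)cc(C(O)(OCC)CO)cc2OC)ccc1O[Si](C)(C)C(C)(C)C
F10 | step 11 | tris-silylated hydroxyacetyl ketone (19 with a free primary hydroxyl next to the ketone) | COc1cc([C@@H](O[Si](C)(C)C(C)(C)C)[C@H](CO[Si](C)(C)C(C)(C)C)Oc2c(OC)cc(C(=O)CO)cc2OC)ccc1O[Si](C)(C)C(C)(C)C
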